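The trans-fused hydroazulene is cut through its seven-membered ring at C7–C8 and C1–C10. The ring's oxygen at C6, oxygen at C10 and one-carbon branch at C8 then map onto a 2-siloxydiene (C7=C6–C5=C1, built on a terpinen-4-ol-derived cyclopentene that already carries C4) and an (E)-4-siloxyvinyl carbenoid (C8–C9=C10). One dirhodium-catalysed operation, cyclopropanation of the C6=C7 enol ether and boat Cope rearrangement of the resulting cis-divinylcyclopropane, makes both bonds, closes the seven-membered ring and sets C1 and C10. Its precursor is bis-silylated dienol ether 9, paired with diazo ester 13, whose E geometry comes from an elimination.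

Key step: step 9

Remark (numbering and faces): ring A is C1–C5, ring B is C1, C5–C10; C11–C13 are the isopropyl group on C4, C14 the methyl on C1, C15 the carbon on C8; β is the face carrying H-5 and the C6, C9 and C10 oxygens in the target, α the face of C14 and the C4 oxygen.

Remark (assumption on the catalyst hand): the sense known for the S catalyst with styrene and methyl aryldiazoacetates, (1R,2S), is transposed to the C6=C7 enol ether with the cyclopentenyl group in the role of the aryl group; this calls for Rh2(S-DOSP)4, and if the enol ether does not follow that sense the R catalyst takes its place with nothing else changed.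

Remark (spectator group): the carbenoid carries an ethyl ester because ethyl diazoacetate is the commercial entry; the ester is reduced away in step 12.

Step 1
Reactants: 1 (S)-terpinen-4-ol
Product: 2 triethylsilyl ether of (S)-terpinen-4-ol
Conditions: TESOTf, 2,6-lutidine, CH2Cl2, 0 °C → rt
Reagents that add atoms: triethylsilyl triflate, CC[Si](CC)(CC)OS(=O)(=O)C(F)(F)F
Why: Silyl ether formation on a hindered tertiary alcohol with a silyl triflate and a non-nucleophilic base leaves the stereocentre (the later C4) untouched, and is done first so that the hydroxyl can neither form a hemiketal after ring cleavage nor become a second dehydration site in step 3.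

Step 2
Reactants: 2 triethylsilyl ether of (S)-terpinen-4-ol
Product: 4 (3S)-6-oxo-3-(propan-2-yl)-3-(triethylsilyloxy)heptanal, via ozonide 3 (not isolated)
Conditions: O3, CH2Cl2, −78 °C; then PPh3, −78 °C → rt
Reagents that add atoms: ozone, [O-][O+]=O
Why: Ozonolysis with reductive work-up cleaves the only alkene to a methyl ketone and an aldehyde without touching the silyl ether or the quaternary stereocentre.

Step 3
Reactants: 4 (3S)-6-oxo-3-(propan-2-yl)-3-(triethylsilyloxy)heptanal
Product: 6 (5R)-2-methyl-5-(propan-2-yl)-5-(triethylsilyloxy)cyclopent-1-ene-1-carbaldehyde, via aldol adduct 5 (not isolated)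
Conditions: piperidine, AcOH, toluene, 60 °C
Reagents that add atoms: none
Why: Amine-catalysed intramolecular aldol condensation (5-enolexo) makes the aldehyde the enamine donor and the methyl ketone the acceptor, which gives the cyclopentene carbaldehyde and not the acetylcyclopentene, and acid-assisted dehydration should go through the free tertiary hydroxyl of 5 and spare the silyl ether.

Step 4
Reactants: 6 (5R)-2-methyl-5-(propan-2-yl)-5-(triethylsilyloxy)cyclopent-1-ene-1-carbaldehyde
Product: 7 1-[(5R)-2-methyl-5-(propan-2-yl)-5-(triethylsilyloxy)cyclopent-1-en-1-yl]ethan-1-ol (both carbinol epimers)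
Conditions: MeMgBr, THF, −78 → 0 °C; aq. NH4Cl
Reagents that add atoms: methylmagnesium bromide, C[Mg]Br
Why: Grignard 1,2-addition to the enal brings in C7; the new carbinol centre forms as a mixture that is erased in step 5.

Step 5
Reactants: 7 1-[(5R)-2-methyl-5-(propan-2-yl)-5-(triethylsilyloxy)cyclopent-1-en-1-yl]ethan-1-ol
Product: 8 1-[(5R)-2-methyl-5-(propan-2-yl)-5-(triethylsilyloxy)cyclopent-1-en-1-yl]ethan-1-one
Conditions: Dess–Martin periodinane, CH2Cl2, 0 °C → rt
Reagents that add atoms: none
Why: Dess–Martin oxidation of a secondary allylic alcohol to the enone is mild enough for the tertiary silyl ether and creates no stereocentre.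

Step 6
Reactants: 8 1-[(5R)-2-methyl-5-(propan-2-yl)-5-(triethylsilyloxy)cyclopent-1-en-1-yl]ethan-1-one
Product: 9 (5R)-1-[1-(tert-butyldimethylsilyloxy)ethenyl]-2-methyl-5-(propan-2-yl)-5-(triethylsilyloxy)cyclopent-1-ene
Conditions: TBSOTf, Et3N, CH2Cl2, 0 °C
Reagents that add atoms: tert-butyldimethylsilyl triflate, CC(C)(C)[Si](C)(C)OS(=O)(=O)C(F)(F)F
Why: Soft enolisation and O-silylation can only take place at the acetyl methyl group, the sole α-carbon bearing hydrogen, and so gives the cross-conjugated 2-siloxydiene C7=C6–C5=C1.

Step 7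
Reactants: 10 ethyl diazoacetate; 11 (tert-butyldimethylsilyloxy)acetaldehyde
Product: 12 ethyl 4-(tert-butyldimethylsilyloxy)-2-diazo-3-hydroxybutanoate (racemic)
Conditions: DBU (10 mol %), MeCN, 0 °C → rt
Reagents that add atoms: none
Why: Base-catalysed aldol-type addition of the nucleophilic diazo carbon to an aldehyde joins C8 to C9; the carbinol stereocentre is lost in step 8.

Step 8
Reactants: 12 ethyl 4-(tert-butyldimethylsilyloxy)-2-diazo-3-hydroxybutanoate
Product: 13 ethyl (E)-4-(tert-butyldimethylsilyloxy)-2-diazobut-3-enoate
Conditions: POCl3, Et3N, CH2Cl2, 0 °C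
Reagents that add atoms: none
Why: Dehydration of a β-hydroxy-α-diazo ester to the vinyldiazo ester, assisted by the diazo carbon, should give the E enol ether because the siloxy group avoids allylic strain with the diazo ester as the alkene forms, whereas direct O-silylation of a 4-oxobutanoate would favour the Z isomer that the Cope step cannot use.

Step 9
Reactants: 9 (5R)-1-[1-(tert-butyldimethylsilyloxy)ethenyl]-2-methyl-5-(propan-2-yl)-5-(triethylsilyloxy)cyclopent-1-ene; 13 ethyl (E)-4-(tert-butyldimethylsilyloxy)-2-diazobut-3-enoate
Product: 15 ethyl ester of the bicyclic 5,8-diene (C5=C6 enol silyl ether; C8=C9; 10β-OTBS; 4α-OTES; C14 α), via cis-divinylcyclopropane 14 (not isolated)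
Conditions: Rh2(S-DOSP)4 (1 mol %), hexanes, −40 °C, slow addition of 13 (1.5 equiv); then 60 °C
Reagents that add atoms: none
Why: Rh2(S-DOSP)4 turns 13 into a donor/acceptor vinylcarbenoid that adds in a concerted, asynchronous [2+1] fashion to the electron-rich, unhindered C6=C7 enol ether (the tetrasubstituted C5=C1 bond is left alone) with its vinyl group cis to the cyclopentenyl group, and the strain of the resulting cis-divinylcyclopropane 14 then drives a [3,3] shift that breaks C6–C8 and makes C1–C10. The closest known reaction type is exactly this tandem cyclopropanation/Cope rearrangement (formal [4+3] cycloaddition) of vinyldiazoacetates with dienes, 2-siloxydienes included; the 4-siloxy substituent on the carbenoid is the unusual element. Ring B is closed by the sigmatropic C1–C10 bond formation through the boat transition state that a cis-divinylcyclopropane is forced to use. In that boat the groups trans to the three-membered ring on each vinyl terminus, the siloxy group on C10 and C2 on C1, finish on the same face of ring B while the C14 methyl lies over the cyclopropane (hence the warming), which fixes C10 relative to C1. Their absolute sense, that is C10 entering C1 syn to the isopropyl group on C4, is relayed from the cyclopropane and therefore from the enol ether face chosen by the catalyst. The step needs site selectivity (enol ether electronics), cis-cyclopropane selectivity (inherent in donor/acceptor carbenoids) and face selectivity (catalyst; hydrocarbon solvent and low temperature also disfavour attack at the siloxy-bearing carbenoid terminus).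

Step 10
Reactants: 15 ethyl ester of the bicyclic 5,8-diene
Product: 16 trans-fused hydroxy ketone (C6 ketone; H-5 β; 4α-OH; 10β-OTBS; C8=C9 ethyl ester)
Conditions: HF·pyridine, pyridine, THF, 0 °C → rt
Reagents that add atoms: none
Why: Buffered HF·pyridine cleaves the silyl enol ether and the tertiary triethylsilyl ether while the hindered secondary C10 silyl ether survives (fluoride-assisted desilylation and ketonisation), and ketonisation by this small acid should place H-5 on the β face, because C6 then moves toward the methyl/oxygen side of ring A instead of into the isopropyl group and C10, giving the trans-fused ketone that is also the more stable epimer (C4–OH···O=C6 hydrogen bond); the medium is kept free of base so that C8=C9 cannot slide into conjugation with the new ketone.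

Step 11
Reactants: 16 trans-fused hydroxy ketone
Product: 17 4α,6β-diol (10β-OTBS; C8=C9 ethyl ester)
Conditions: Me4NBH(OAc)3, AcOH/MeCN, −30 → 0 °C
Reagents that add atoms: none
Why: Evans–Saksena reduction: the C4 hydroxyl binds the borohydride and hands hydride to the α face of C6 through a six-membered transition state, which sets the 6β-hydroxyl (1,3-anti to the 4α-hydroxyl) and leaves the enoate alone.

Step 12
Reactants: 17 4α,6β-diol ethyl ester
Product: 18 4α,6β,15-triol (10β-OTBS; C8=C9)
Conditions: iBu2AlH (excess), CH2Cl2, −78 → 0 °C; Rochelle salt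
Reagents that add atoms: none
Why: 1,2-Reduction of the conjugated ester by the aluminium hydride gives the C15 allylic alcohol without affecting the alkene, the silyl ether or any stereocentre.

Step 13
Reactants: 18 4α,6β,15-triol
Product: 19 4α,6β,10β,15-tetraol (C8=C9)
Conditions: Bu4NF, THF, rt
Reagents that add atoms: none
Why: Fluoride desilylation frees the C10 hydroxyl, now that no ketone or ester is present to suffer from the basic fluoride.

Step 14
Reactants: 19 4α,6β,10β,15-tetraol
Product: 20 8β,9β-epoxide of the tetraol
Conditions: VO(acac)2 (5 mol %), tBuOOH, CH2Cl2, 0 °C → rt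
Reagents that add atoms: tert-butyl hydroperoxide, CC(C)(C)OO
Why: Vanadium-catalysed hydroxyl-directed epoxidation delivers oxygen to the only alkene on the face of the allylic C10 hydroxyl (the homoallylic C6 hydroxyl points the same way), which sets C9 (and transiently C8) with the epoxide oxygen β.

Step 15
Reactants: 20 8β,9β-epoxide of the tetraol
Product: 21 15-iodo-8β,9β-epoxide (4α,6β,10β-triol)
Conditions: PPh3, I2, imidazole, THF, 0 °C
Reagents that add atoms: iodine, II
Why: Appel-type iodination under Garegg–Samuelsson conditions converts the single primary alcohol selectively at low temperature and creates no stereocentre.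

Step 16
Reactants: 21 15-iodo-8β,9β-epoxide
Product: 22 4α,6β,9β,10β-tetraol with the C8=C15 exocyclic methylene
Conditions: Zn dust, EtOH, 70 °C
Reagents that add atoms: none
Why: Zinc insertion into the C–I bond and β-elimination open the epoxide (reductive opening of a 2,3-epoxy iodide to the transposed allylic alcohol), which gives C8=C15 and keeps the C9–O bond, hence the 9β-hydroxyl cis to the 10β-hydroxyl.

Step 17
Reactants: 22 4α,6β,9β,10β-tetraol
Product: 23 9,10-acetonide (4α,6β-diol)
Conditions: Me2C(OMe)2, PPTS, CH2Cl2, 0 °C → rt
Reagents that add atoms: 2,2-dimethoxypropane, COC(C)(C)OC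
Why: Acid-catalysed transacetalisation takes the cis-vicinal diol as its five-membered acetonide in preference to the 1,3-anti diol that contains the tertiary C4 hydroxyl.

Step 18
Reactants: 23 9,10-acetonide
Product: 24 6β-(3-methylbutanoate) of the 9,10-acetonide
Conditions: (iPrCH2CO)2O, Et3N, DMAP (cat.), CH2Cl2, rt
Reagents that add atoms: 3-methylbutanoic anhydride, CC(C)CC(=O)OC(=O)CC(C)C
Why: DMAP-catalysed acylation reaches the only free secondary alcohol (C6), the tertiary C4 hydroxyl being inert under these conditions.

Step 19
Reactants: 24 6β-(3-methylbutanoate) of the 9,10-acetonide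
Product: 25 target, (1S,4R,5S,6S,9R,10S)-4,9,10-trihydroxy-8(15)-ene 6-(3-methylbutanoate)
Conditions: AcOH/H2O (4:1), 40 °C
Reagents that add atoms: none
Why: Mild acid hydrolysis of the acetonide frees the 9,10-diol without cleaving the ester or ionising the allylic C9 alcohol.

Compound list
1 | (S)-terpinen-4-ol, (1S)-4-methyl-1-(propan-2-yl)cyclohex-3-en-1-ol | CC1=CC[C@](O)(C(C)C)CC1 | starting material
2 | triethyl{[(1S)-4-methyl-1-(propan-2-yl)cyclohex-3-en-1-yl]oxy}silane | CC1=CC[C@](O[Si](CC)(CC)CC)(C(C)C)CC1 | intermediate
3 | ozonide of 2 (1,2,4-trioxolane across the former alkene; both epimers at the new centres) | CC12CC[C@@](O[Si](CC)(CC)CC)(C(C)C)CC(OO1)O2 | intermediate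
4 | (3S)-6-oxo-3-(propan-2-yl)-3-(triethylsilyloxy)heptanal | CC(=O)CC[C@@](O[Si](CC)(CC)CC)(C(C)C)CC=O | intermediate
5 | (5R)-2-hydroxy-2-methyl-5-(propan-2-yl)-5-(triethylsilyloxy)cyclopentane-1-carbaldehyde (aldol adduct; epimers at C1 and C2) | O=CC1C(C)(O)CC[C@@]1(O[Si](CC)(CC)CC)C(C)C | intermediate
6 | (5R)-2-methyl-5-(propan-2-yl)-5-(triethylsilyloxy)cyclopent-1-ene-1-carbaldehyde | O=CC1=C(C)CC[C@@]1(O[Si](CC)(CC)CC)C(C)C | intermediate
7 | 1-[(5R)-2-methyl-5-(propan-2-yl)-5-(triethylsilyloxy)cyclopent-1-en-1-yl]ethan-1-ol (both carbinol epimers) | CC(O)C1=C(C)CC[C@@]1(O[Si](CC)(CC)CC)C(C)C | intermediate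
8 | 1-[(5R)-2-methyl-5-(propan-2-yl)-5-(triethylsilyloxy)cyclopent-1-en-1-yl]ethan-1-one | CC(=O)C1=C(C)CC[C@@]1(O[Si](CC)(CC)CC)C(C)C | intermediate
9 | 2-siloxydiene, (5R)-1-[1-(tert-butyldimethylsilyloxy)ethenyl]-2-methyl-5-(propan-2-yl)-5-(triethylsilyloxy)cyclopent-1-ene | C=C(O[Si](C)(C)C(C)(C)C)C1=C(C)CC[C@@]1(O[Si](CC)(CC)CC)C(C)C | intermediate
10 | ethyl diazoacetate | CCOC(=O)C=[N+]=[N-] | starting material
11 | (tert-butyldimethylsilyloxy)acetaldehyde | O=CCO[Si](C)(C)C(C)(C)C | starting material
12 | ethyl 4-(tert-butyldimethylsilyloxy)-2-diazo-3-hydroxybutanoate (racemic) | CCOC(=O)C(=[N+]=[N-])C(O)CO[Si](C)(C)C(C)(C)C | intermediate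
13 | ethyl (E)-4-(tert-butyldimethylsilyloxy)-2-diazobut-3-enoate | CCOC(=O)C(=[N+]=[N-])/C=C/O[Si](C)(C)C(C)(C)C | intermediate
14 | cis-divinylcyclopropane: ethyl 2-(tert-butyldimethylsilyloxy)-1-[(E)-2-(tert-butyldimethylsilyloxy)ethenyl]-2-[(5R)-2-methyl-5-(propan-2-yl)-5-(triethylsilyloxy)cyclopent-1-en-1-yl]cyclopropane-1-carboxylate, alkenyl groups cis | CCOC(=O)[C@]1(/C=C/O[Si](C)(C)C(C)(C)C)C[C@@]1(O[Si](C)(C)C(C)(C)C)C2=C(C)CC[C@@]2(O[Si](CC)(CC)CC)C(C)C | intermediate
15 | bicyclic 5,8-diene: ethyl ester (C15) on C8, C5=C6 enol TBS ether, C8=C9, 10β-OTBS, 4α-OTES with 4β-isopropyl, C14 methyl α on C1 | CCOC(=O)C1=C[C@@H](O[Si](C)(C)C(C)(C)C)[C@@]2(C)CC[C@@](O[Si](CC)(CC)CC)(C(C)C)C2=C(O[Si](C)(C)C(C)(C)C)C1 | intermediate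
16 | trans-fused hydroxy ketone: C6 ketone, H-5 β, 4α-OH, 10β-OTBS, C8=C9 ethyl ester | CCOC(=O)C1=C[C@@H](O[Si](C)(C)C(C)(C)C)[C@@]2(C)CC[C@@](O)(C(C)C)[C@@H]2C(=O)C1 | intermediate
17 | 4α,6β-diol, 10β-OTBS, C8=C9 ethyl ester | CCOC(=O)C1=C[C@@H](O[Si](C)(C)C(C)(C)C)[C@@]2(C)CC[C@@](O)(C(C)C)[C@@H]2[C@@H](O)C1 | intermediate
18 | 4α,6β,15-triol, 10β-OTBS, C8=C9 | OCC1=C[C@@H](O[Si](C)(C)C(C)(C)C)[C@@]2(C)CC[C@@](O)(C(C)C)[C@@H]2[C@@H](O)C1 | intermediate
19 | 4α,6β,10β,15-tetraol, C8=C9 | OCC1=C[C@@H](O)[C@@]2(C)CC[C@@](O)(C(C)C)[C@@H]2[C@@H](O)C1 | intermediate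
20 | 8β,9β-epoxy-4α,6β,10β,15-tetraol | OC[C@]12O[C@H]1[C@@H](O)[C@@]3(C)CC[C@@](O)(C(C)C)[C@@H]3[C@@H](O)C2 | intermediate
21 | 15-iodo-8β,9β-epoxy-4α,6β,10β-triol | IC[C@]12O[C@H]1[C@@H](O)[C@@]3(C)CC[C@@](O)(C(C)C)[C@@H]3[C@@H](O)C2 | intermediate
22 | 4α,6β,9β,10β-tetraol with C8=C15 exocyclic methylene | C=C1C[C@H](O)[C@@H]2[C@](C)(CC[C@@]2(O)C(C)C)[C@H](O)[C@@H]1O | intermediate
23 | 9,10-acetonide of 22 | C=C1C[C@H](O)[C@@H]2[C@](C)(CC[C@@]2(O)C(C)C)[C@@H]3OC(C)(C)O[C@H]13 | intermediate
24 | 6β-(3-methylbutanoate) of 23 | C=C1C[C@H](OC(=O)CC(C)C)[C@@H]2[C@](C)(CC[C@@]2(O)C(C)C)[C@@H]3OC(C)(C)O[C@H]13 | intermediate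
25 | CNP0204264.1, (1S,4R,5S,6S,9R,10S)-4,9,10-trihydroxy-8(15)-ene 6-(3-methylbutanoate) (numbering as in the remark) | C=C1C[C@H](OC(=O)CC(C)C)[C@@H]2[C@](C)(CC[C@@]2(O)C(C)C)[C@H](O)[C@@H]1O | target

Total step count: 19 steps.
Longest linear sequence: 17 steps (steps 1–6 and 9–19, from (S)-terpinen-4-ol); the diazo ester arm is 2 steps.

Steps most likely to fail

Step 9. The carbenoid may add to the wrong face of the C6=C7 enol ether (catalyst hand and C4 stereocentre mismatched, or the transposed sense of induction not holding), or react through its siloxy-bearing terminus, so that little of the right cyclopropane forms. Fallback: stereocontrol is taken out of the key step and replaced by separation. Compounds 9 and 13 are combined under the same tandem conditions with achiral Rh2(OOct)4 (dirhodium tetraoctanoate), both enol ether faces are allowed to react, and the unwanted product, the C1,C10-diastereomer of 15, F1, is removed by chromatography. This is possible because the fixed C4 centre makes the two cycloheptadienes diastereomers. The fallback sets out from 9 and 13 and comes back at 15.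

Step 10. Delivery of the C5 proton from the more open α face (approach control) would give the cis-fused ketone. Correction with base is excluded, because C7 is α to the ketone as well as allylic, so alkene migration into conjugation and loss of the C10 silyloxy group would follow. Fallback: the proton is delivered under reagent control by a Lewis acid-assisted chiral Brønsted acid. Compound 15 is treated in toluene at −78 °C with catalytic BINOL·SnCl4 (the BINOL enantiomer matched to β-face delivery) and 2,6-dimethylphenol as the stoichiometric proton source. This should convert the silyl enol ether into the trans-fused ketone that still carries its C4 triethylsilyl ether, F2; HF·pyridine then removes that silyl ether. The fallback sets out from 15 and comes back at 16.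

Step 3. β-Elimination of the C4 silyloxy group from the aldehyde enamine may compete with cyclisation, or with dehydration through the new tertiary hydroxyl, and would destroy the stereocentre. Fallback: bond formation and dehydration are separated. Compound 4 is cyclised with (S)-proline in DMSO at room temperature, an enamine aldol addition that stops at the β-hydroxy aldehyde 5, which is now isolated. Only its free tertiary hydroxyl is then activated with MsCl and Et3N in CH2Cl2 at 0 °C; the mesylate of 5, F3, eliminates in the flask (E1cB) to the enal. The fallback sets out from 4 and comes back at 6.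

Further compounds
F1 | step 9 | C1,C10-diastereomer of 15 (10α-OTBS, C14 methyl β, other groups as in 15) | CCOC(=O)C1=C[C@H](O[Si](C)(C)C(C)(C)C)[C@]2(C)CC[C@@](O[Si](CC)(CC)CC)(C(C)C)C2=C(O[Si](C)(C)C(C)(C)C)C1
F2 | step 10 | trans-fused C6 ketone with 4α-OTES and 10β-OTBS, C8=C9 ethyl ester | CCOC(=O)C1=C[C@@H](O[Si](C)(C)C(C)(C)C)[C@@]2(C)CC[C@@](O[Si](CC)(CC)CC)(C(C)C)[C@@H]2C(=O)C1
F3 | step 3 | methanesulfonate of aldol adduct 5 | O=CC1C(C)(OS(C)(=O)=O)CC[C@@]1(O[Si](CC)(CC)CC)C(C)C
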